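The target is an achiral tridepside: ring A (2,4,5-trimethoxy-6-methylbenzoyl), ring B (orsellinate), ring C (orsellinic acid). It has no stereocentre, so no stereocontrol is needed; the stereocentres that arise in the key step vanish on aromatisation.
Ring C is cut through C1–C6 and C2–C3. Its C3, C4 (acylated oxygen), C5 and C6 (methyl) are C3–C6 of 4-hydroxy-6-methyl-2-pyrone with both substituents already in place. C1 (CO2H) and C2 (OH) are two adjacent malonate carbons at the ketene acetal level.
Further cuts: the acyl–oxygen bond between the ring B carbonyl and the pyrone oxygen, the acyl–oxygen bond between the ring A carbonyl and O–C4 of ring B, and the C6–CH3 bond of ring A.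
Forward: ring A acid (methylation, oxidation), ester with the C4 hydroxyl of 2,4-dihydroxy-6-methylbenzaldehyde, benzyl ether, oxidation to the ring A–ring B acid, O-acylation of the pyrone.
Ring C then forms by [4+2] addition with loss of CO2 and silanol, and hydrogenolysis ends the route.

Key step: step 8

Assumption: 2,4,5-trimethoxybenzaldehyde, 2,4-dihydroxy-6-methylbenzaldehyde, 4-hydroxy-6-methyl-2-pyrone and bis(trimethylsilyl) malonate are taken as commercial; flask intermediates with transient stereocentres are racemic and drawn without descriptors.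

Step 1
Reactants: 1 2,4,5-trimethoxybenzaldehyde
Product: 5 2,4,5-trimethoxy-6-methylbenzaldehyde, via lithium α-amino alkoxide 2 (not isolated), via C6-lithiated α-amino alkoxide 3 (not isolated), via C6-methylated α-amino alkoxide 4 (not isolated)
Conditions: MeNHCH2CH2NMe2, n-BuLi, THF, −20 °C; 1; n-BuLi (3 equiv), −20 °C; MeI, −78 °C → rt; 10% aq HCl
Reagents that add atoms: iodomethane, CI
Why: Directed ortho-lithiation through an in situ α-amino alkoxide: the lithium amide adds to the formyl group and masks it, its chelating diamine arm together with the C5 methoxy group should guide n-BuLi to C6–H rather than to C3–H between two methoxy groups, MeI alkylates the aryllithium, and aqueous acid collapses the hemiaminal back to the aldehyde.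

Step 2
Reactants: 5 2,4,5-trimethoxy-6-methylbenzaldehyde
Product: 6 2,4,5-trimethoxy-6-methylbenzoic acid
Conditions: NaClO2, NaH2PO4, 2-methyl-2-butene (excess), t-BuOH–H2O, rt
Reagents that add atoms: sodium chlorite, [Na+].[O-]Cl=O
Why: Pinnick oxidation takes hindered, electron-rich benzaldehydes to the benzoic acids under buffered conditions, and the excess alkene traps HOCl before it can chlorinate the free C3 position of the trimethoxyarene.

Step 3
Reactants: 6 2,4,5-trimethoxy-6-methylbenzoic acid; 7 2,4-dihydroxy-6-methylbenzaldehyde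
Product: 9 4-formyl-3-hydroxy-5-methylphenyl 2,4,5-trimethoxy-6-methylbenzoate, via mixed trifluoroacetic anhydride 8 (not isolated)
Conditions: (CF3CO)2O, PhMe, rt
Reagents that add atoms: none
Why: Depside esterification through a mixed trifluoroacetic anhydride, the classical activation for di-ortho-substituted electron-rich benzoic acids, should acylate only the C4 hydroxyl of 7 because the C2 hydroxyl is locked in a hydrogen bond to the formyl oxygen.

Step 4
Reactants: 9 4-formyl-3-hydroxy-5-methylphenyl 2,4,5-trimethoxy-6-methylbenzoate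
Product: 10 3-(benzyloxy)-4-formyl-5-methylphenyl 2,4,5-trimethoxy-6-methylbenzoate
Conditions: BnBr, K2CO3, DMF, rt
Reagents that add atoms: benzyl bromide, BrCc1ccccc1
Why: Williamson etherification of the chelated phenol proceeds with K2CO3 in DMF, while the di-ortho-substituted aryl ester is too hindered for attack by carbonate or phenoxide at room temperature.

Step 5
Reactants: 10 3-(benzyloxy)-4-formyl-5-methylphenyl 2,4,5-trimethoxy-6-methylbenzoate
Product: 11 2-(benzyloxy)-6-methyl-4-[(2,4,5-trimethoxy-6-methylbenzoyl)oxy]benzoic acid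
Conditions: NaClO2, NaH2PO4, 2-methyl-2-butene (excess), THF–t-BuOH–H2O, rt
Reagents that add atoms: sodium chlorite, [Na+].[O-]Cl=O
Why: A second Pinnick oxidation at about pH 4 leaves aryl ester, benzyl ether and methyl ethers untouched, and carrying ring B at the aldehyde level up to this point makes an ester protecting group for its carboxyl unnecessary.

Step 6
Reactants: 11 2-(benzyloxy)-6-methyl-4-[(2,4,5-trimethoxy-6-methylbenzoyl)oxy]benzoic acid; 12 4-hydroxy-6-methyl-2H-pyran-2-one
Product: 14 6-methyl-2-oxo-2H-pyran-4-yl 2-(benzyloxy)-6-methyl-4-[(2,4,5-trimethoxy-6-methylbenzoyl)oxy]benzoate, via acid chloride 13 (not isolated)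
Conditions: (COCl)2, DMF (cat.), CH2Cl2, 0 °C → rt, evaporate; 12, Et3N, CH2Cl2, 0 °C → rt (no DMAP)
Reagents that add atoms: none
Why: Acid chloride formation under Vilsmeier-type DMF catalysis and O-acylation of the triethylammonium pyronate is the known kinetic course for 4-hydroxy-6-methyl-2-pyrone with acyl chlorides, and the absence of DMAP or cyanide together with the hindered aroyl group should prevent the acyl shift from oxygen to C3.

Step 7
Reactants: 15 bis(trimethylsilyl) malonate
Product: 16 trimethylsilyl 3,3-bis[(trimethylsilyl)oxy]prop-2-enoate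
Conditions: TMSOTf, Et3N, Et2O, 0 °C → rt; decant from the ammonium salt, distil under reduced pressure
Reagents that add atoms: trimethylsilyl trifluoromethanesulfonate, C[Si](C)(C)OS(=O)(=O)C(F)(F)F
Why: Soft enolisation and O-silylation of a malonate with TMSOTf/Et3N (silyl ketene acetal formation) should give 16 as one compound, because the fast 1,5-silyl shift between the two carboxyl units, which would scramble a mixed alkyl silyl malonate, is degenerate when all three groups are trimethylsilyl.

Step 8
Reactants: 14 6-methyl-2-oxo-2H-pyran-4-yl 2-(benzyloxy)-6-methyl-4-[(2,4,5-trimethoxy-6-methylbenzoyl)oxy]benzoate; 16 trimethylsilyl 3,3-bis[(trimethylsilyl)oxy]prop-2-enoate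
Product: 20 4-({2-(benzyloxy)-6-methyl-4-[(2,4,5-trimethoxy-6-methylbenzoyl)oxy]benzoyl}oxy)-2-hydroxy-6-methylbenzoic acid, via bridged bicyclic lactone 17 (not isolated), via cyclohexadiene 18 (not isolated), via silylated arene 19 (not isolated)
Conditions: 16 (4 equiv), TMSOTf (0.2 equiv), PhMe, −40 °C → rt; Et3N (0.3 equiv), then 110 °C (sealed tube); THF–1 M aq citric acid, rt
Reagents that add atoms: none
Why: Proposed new method: TMSOTf silylates the lactone carbonyl of 14 to a 2-silyloxypyrylium ion, the nucleophilic CH carbon of 16 adds to its C6 (ring C bond C1–C6), and pyrone C3, now the α-carbon of a cyclic silyl ketene acetal, closes onto the bis(silyloxy)carbenium carbon (ring C bond C2–C3), so that the six-membered carbocycle is closed in a polar, strongly asynchronous [4+2] mode as the bridged lactone 17. On heating, 17 loses CO2 by retro-[4+2] to give diene 18, 1,2-elimination of trimethylsilanol across C1–C2 aromatises it to 19, and the citric acid work-up cleaves the silyl ester and the aryl silyl ether. The closest known reaction types are the inverse-electron-demand Diels–Alder reaction of ester-activated 2-pyrones with ketene acetals (benzoates after loss of CO2 and alcohol), the thermal cycloaddition of 4-alkoxy-6-methyl-2-pyrones to acetylenic esters, the carbanion-induced ring transformation of 2-pyranones into arenes (the same two bonds, made stepwise) and silyl-triflate-catalysed Mukaiyama–Michael additions; a 2-pyrone without an acceptor group and a malonate-derived ketene acetal have not been combined in this way. The three stereocentres of 17 and the single one of 18 are transient and disappear on aromatisation, so neither facial nor endo/exo control is required. The step needs attack at C6 rather than at C4 (addition–elimination of the aroate) or at the aroyl carbonyl: C6 carries only a methyl group and is the least donor-stabilised pyrylium position, the benzyloxy and methyl groups flanking the ring B carbonyl block direct acyl transfer and screen C4, and low temperature in a non-polar solvent holds back ionisation to an acylium ion. Because the three silyl groups of 16 are identical, silyl migration among its oxygens is degenerate and closure on either carboxyl carbon gives the same ring C.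

Step 9
Reactants: 20 4-({2-(benzyloxy)-6-methyl-4-[(2,4,5-trimethoxy-6-methylbenzoyl)oxy]benzoyl}oxy)-2-hydroxy-6-methylbenzoic acid
Product: 21 2-hydroxy-4-({2-hydroxy-6-methyl-4-[(2,4,5-trimethoxy-6-methylbenzoyl)oxy]benzoyl}oxy)-6-methylbenzoic acid (CNP0328932.0)
Conditions: H2 (1 atm), 10% Pd/C, EtOAc, rt
Reagents that add atoms: none
Why: Catalytic hydrogenolysis of the aryl benzyl ether, the customary last step of depside syntheses, leaves the two aryl esters, the methyl ethers and the salicylic acid unit intact.

Compound list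
1 | 2,4,5-trimethoxybenzaldehyde | COc1cc(OC)c(C=O)cc1OC | starting material
2 | lithium {[2-(dimethylamino)ethyl](methyl)amino}(2,4,5-trimethoxyphenyl)methanolate (racemic) | [Li]OC(N(C)CCN(C)C)c1cc(OC)c(OC)cc1OC | intermediate
3 | C6-lithiated derivative of 2 (racemic) | [Li]OC(N(C)CCN(C)C)c1c([Li])c(OC)c(OC)cc1OC | intermediate
4 | lithium {[2-(dimethylamino)ethyl](methyl)amino}(2,4,5-trimethoxy-6-methylphenyl)methanolate (racemic) | [Li]OC(N(C)CCN(C)C)c1c(C)c(OC)c(OC)cc1OC | intermediate
5 | 2,4,5-trimethoxy-6-methylbenzaldehyde | COc1cc(OC)c(C=O)c(C)c1OC | intermediate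
6 | 2,4,5-trimethoxy-6-methylbenzoic acid | COc1cc(OC)c(C(=O)O)c(C)c1OC | intermediate
7 | 2,4-dihydroxy-6-methylbenzaldehyde | Cc1cc(O)cc(O)c1C=O | starting material
8 | 2,4,5-trimethoxy-6-methylbenzoic trifluoroacetic anhydride | COc1cc(OC)c(C(=O)OC(=O)C(F)(F)F)c(C)c1OC | intermediate
9 | 4-formyl-3-hydroxy-5-methylphenyl 2,4,5-trimethoxy-6-methylbenzoate | COc1cc(OC)c(C(=O)Oc2cc(C)c(C=O)c(O)c2)c(C)c1OC | intermediate
10 | 3-(benzyloxy)-4-formyl-5-methylphenyl 2,4,5-trimethoxy-6-methylbenzoate | COc1cc(OC)c(C(=O)Oc2cc(C)c(C=O)c(OCc3ccccc3)c2)c(C)c1OC | intermediate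
11 | 2-(benzyloxy)-6-methyl-4-[(2,4,5-trimethoxy-6-methylbenzoyl)oxy]benzoic acid | COc1cc(OC)c(C(=O)Oc2cc(C)c(C(=O)O)c(OCc3ccccc3)c2)c(C)c1OC | intermediate
12 | 4-hydroxy-6-methyl-2H-pyran-2-one | CC1=CC(O)=CC(=O)O1 | starting material
13 | 2-(benzyloxy)-6-methyl-4-[(2,4,5-trimethoxy-6-methylbenzoyl)oxy]benzoyl chloride | COc1cc(OC)c(C(=O)Oc2cc(C)c(C(=O)Cl)c(OCc3ccccc3)c2)c(C)c1OC | intermediate
14 | 6-methyl-2-oxo-2H-pyran-4-yl 2-(benzyloxy)-6-methyl-4-[(2,4,5-trimethoxy-6-methylbenzoyl)oxy]benzoate | COc1cc(OC)c(C(=O)Oc2cc(C)c(C(=O)OC3=CC(=O)OC(C)=C3)c(OCc3ccccc3)c2)c(C)c1OC | intermediate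
15 | bis(trimethylsilyl) malonate | C[Si](C)(C)OC(=O)CC(=O)O[Si](C)(C)C | starting material
16 | trimethylsilyl 3,3-bis[(trimethylsilyl)oxy]prop-2-enoate | C[Si](C)(C)OC(=O)C=C(O[Si](C)(C)C)O[Si](C)(C)C | intermediate
17 | trimethylsilyl 5-({2-(benzyloxy)-6-methyl-4-[(2,4,5-trimethoxy-6-methylbenzoyl)oxy]benzoyl}oxy)-1-methyl-3-oxo-8,8-bis[(trimethylsilyl)oxy]-2-oxabicyclo[2.2.2]oct-5-ene-7-carboxylate (racemic, endo/exo not defined) | CC12OC(=O)C(C(OC(=O)c3c(C)cc(OC(=O)c4c(C)c(OC)c(OC)cc4OC)cc3OCc3ccccc3)=C1)C(O[Si](C)(C)C)(O[Si](C)(C)C)C2C(=O)O[Si](C)(C)C | intermediate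
18 | trimethylsilyl 4-({2-(benzyloxy)-6-methyl-4-[(2,4,5-trimethoxy-6-methylbenzoyl)oxy]benzoyl}oxy)-2-methyl-6,6-bis[(trimethylsilyl)oxy]cyclohexa-2,4-diene-1-carboxylate (racemic) | CC1=CC(OC(=O)c2c(C)cc(OC(=O)c3c(C)c(OC)c(OC)cc3OC)cc2OCc2ccccc2)=CC(O[Si](C)(C)C)(O[Si](C)(C)C)C1C(=O)O[Si](C)(C)C | intermediate
19 | trimethylsilyl 4-({2-(benzyloxy)-6-methyl-4-[(2,4,5-trimethoxy-6-methylbenzoyl)oxy]benzoyl}oxy)-2-methyl-6-[(trimethylsilyl)oxy]benzoate | Cc1cc(OC(=O)c2c(C)cc(OC(=O)c3c(C)c(OC)c(OC)cc3OC)cc2OCc2ccccc2)cc(O[Si](C)(C)C)c1C(=O)O[Si](C)(C)C | intermediate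
20 | 4-({2-(benzyloxy)-6-methyl-4-[(2,4,5-trimethoxy-6-methylbenzoyl)oxy]benzoyl}oxy)-2-hydroxy-6-methylbenzoic acid | COc1cc(OC)c(C(=O)Oc2cc(C)c(C(=O)Oc3cc(C)c(C(=O)O)c(O)c3)c(OCc3ccccc3)c2)c(C)c1OC | intermediate
21 | 2-hydroxy-4-({2-hydroxy-6-methyl-4-[(2,4,5-trimethoxy-6-methylbenzoyl)oxy]benzoyl}oxy)-6-methylbenzoic acid (CNP0328932.0) | COc1cc(OC)c(C(=O)Oc2cc(C)c(C(=O)Oc3cc(C)c(C(=O)O)c(O)c3)c(O)c2)c(C)c1OC | target

Total step count: 9. Longest linear sequence: 8 (steps 1–6, 8 and 9; step 7 is a one-step side branch).

Steps most likely to fail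

Step 8 (new method). Several processes could defeat this step:
- The silylated pyrone may not be electrophilic enough for the attenuated push–pull ketene acetal.
- The sequence may stall after the first C–C bond through loss of the silyl cation.
- Conjugate addition–elimination at C4 may compete.
- Ionisation of the activated aroyl–oxygen bond may hand the ring B acyl group to the ketene acetal.

The fallback uses known depside chemistry and takes ring C ready-made instead of building it. It sets out from acid chloride 13, prepared from 11 as in step 6. Commercial orsellinic acid is esterified at the carboxylate (BnBr, KHCO3, DMF, rt) to benzyl 2,4-dihydroxy-6-methylbenzoate F1. The unchelated C4 hydroxyl of F1 is acylated by 13 (Et3N, DMAP cat., CH2Cl2). This gives benzyl 4-({2-(benzyloxy)-6-methyl-4-[(2,4,5-trimethoxy-6-methylbenzoyl)oxy]benzoyl}oxy)-2-hydroxy-6-methylbenzoate F2. Hydrogenolysis (H2, 10% Pd/C, EtOAc) removes both benzyl groups, and the fallback comes back to the route at 21.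

Step 6. Acylation may be slow because of crowding around the ring B carbonyl. The aroyl group may migrate from oxygen to C3, or the vinylogous anhydride may hydrolyse during purification. The fallback reverses the polarity of the bond formation and sets out from 11 and 12. Pyrone 12 is sulfonylated (TsCl, Et3N, CH2Cl2) to 6-methyl-2-oxo-2H-pyran-4-yl 4-methylbenzenesulfonate F3. Acid 11 is converted with Cs2CO3 in DMF into cesium 2-(benzyloxy)-6-methyl-4-[(2,4,5-trimethoxy-6-methylbenzoyl)oxy]benzoate F4. This unhindered carboxylate oxygen displaces the sulfonate at pyrone C4 by conjugate addition–elimination, and the fallback comes back to the route at 14.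

Step 1. Lithiation may compete at C3 between the two methoxy groups. Metalation may be incomplete, or lateral lithiation may lead to a second methylation of the new methyl group. The fallback builds ring A around a methyl group that is already present and sets out from 7.
- Double O-methylation (MeI, K2CO3, DMF) gives 2,4-dimethoxy-6-methylbenzaldehyde F5.
- Baeyer–Villiger oxidation (mCPBA, CH2Cl2) gives 2,4-dimethoxy-6-methylphenyl formate F6.
- Saponification (KOH, MeOH) gives 2,4-dimethoxy-6-methylphenol F7.
- Methylation (MeI, K2CO3) gives 1,2,5-trimethoxy-3-methylbenzene F8.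
- Vilsmeier–Haack formylation (POCl3, DMF) should enter next to the methyl group, para to one methoxy group and ortho to another, rather than between two methoxy groups, as it does in 3,5-dimethoxytoluene.

The fallback comes back to the route at 5.

Further compounds
F1 | step 8 | benzyl 2,4-dihydroxy-6-methylbenzoate | Cc1cc(O)cc(O)c1C(=O)OCc1ccccc1
F2 | step 8 | benzyl 4-({2-(benzyloxy)-6-methyl-4-[(2,4,5-trimethoxy-6-methylbenzoyl)oxy]benzoyl}oxy)-2-hydroxy-6-methylbenzoate | COc1cc(OC)c(C(=O)Oc2cc(C)c(C(=O)Oc3cc(C)c(C(=O)OCc4ccccc4)c(O)c3)c(OCc3ccccc3)c2)c(C)c1OC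
F3 | step 6 | 6-methyl-2-oxo-2H-pyran-4-yl 4-methylbenzenesulfonate | CC1=CC(OS(=O)(=O)c2ccc(C)cc2)=CC(=O)O1
F4 | step 6 | cesium 2-(benzyloxy)-6-methyl-4-[(2,4,5-trimethoxy-6-methylbenzoyl)oxy]benzoate | [Cs+].COc1cc(OC)c(C(=O)Oc2cc(C)c(C(=O)[O-])c(OCc3ccccc3)c2)c(C)c1OC
F5 | step 1 | 2,4-dimethoxy-6-methylbenzaldehyde | COc1cc(C)c(C=O)c(OC)c1
F6 | step 1 | 2,4-dimethoxy-6-methylphenyl formate | COc1cc(C)c(OC=O)c(OC)c1
F7 | step 1 | 2,4-dimethoxy-6-methylphenol | COc1cc(C)c(O)c(OC)c1
F8 | step 1 | 1,2,5-trimethoxy-3-methylbenzene | COc1cc(C)c(OC)c(OC)c1
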